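**Retrosynthetic overview**

1. The free OH on C1 of ring A is made last, from the C–B bond of aryl pinacol boronate 18.
2. Ring A carries OH on C1, the 2-bromophenoxy oxygen on C2, bromine on C3, C4 and C5, and hydrogen on C6. It is cut into the four carbons C3–C6, which are the ring carbons of 2,3,4-tribromothiophene (three adjacent C–Br and one C–H), and the two carbons C1–C2, an alkyne with boron on one end and the aryloxy oxygen on the other.
3. Forward, thiophene 1,1-dioxide 5 and alkynyl boronate 16 join in a Diels–Alder reaction and the sulfur bridge leaves as SO2, so ring A appears fully substituted in one operation.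
4. The alkyne branch starts from 2-bromophenol (ring B bought intact): vinyl ether, dibromide, then double elimination to the ethynyl ether, which is borylated in the same flask as its lithium acetylide. The diene branch starts from tetrabromothiophene: removal of one α-bromine, then oxidation at sulfur.
5. Ring order: ring B is present from the start, ring A is closed in step 7, and the thiophene ring is consumed there.

Key step: step 7

Remark: the target has no stereocentre; the stereocentres that appear on the way (in 4, 10 and 17) are racemic and are lost again. Sulfone 5 and alkynyl boronate 16 are assumed to be handled as cold solutions under argon and used on the day they are made; ethynyl ether 13 is never isolated.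

**Route**

Step 1
Reactants: 1 tetrabromothiophene
Product: 3 2,3,4-tribromothiophene, via thienyllithium 2 (not isolated)
Conditions: n-BuLi (1.0 equiv), THF, −78 °C; then H2O, −78 °C to rt
Reagents that add atoms: none
Why: Bromine–lithium exchange is fastest at an α-position of the perbrominated thiophene because the α-thienyl anion is the best stabilized, so one equivalent of n-butyllithium at low temperature should give only the monolithium compound 2, which water protonates to 3.

Step 2
Reactants: 3 2,3,4-tribromothiophene
Product: 5 2,3,4-tribromothiophene 1,1-dioxide, via S-oxide 4 (not isolated)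
Conditions: urea–H2O2, (CF3CO)2O, MeCN, 0 °C to rt; cold work-up, used the same day
Reagents that add atoms: trifluoroperacetic acid, OOC(=O)C(F)(F)F (made in the flask from hydrogen peroxide, OO, of the urea complex and trifluoroacetic anhydride)
Why: Oxidation of a thiophene at sulfur by a peracid needs the most electrophilic common peracid here because three bromines make the sulfur a poor nucleophile; the S-oxide 4 is oxidized faster than 3 and should not build up, and the product is kept cold and dilute because its free C5–H position allows slow self-dimerization.

Step 3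
Reactants: 6 2-bromophenol, 7 1,2-dibromoethane
Product: 8 1-bromo-2-(2-bromoethoxy)benzene
Conditions: K2CO3, 7 (5 equiv), MeCN, reflux
Reagents that add atoms: 1,2-dibromoethane (compound 7), BrCCBr
Why: Williamson ether synthesis, in which the phenoxide displaces one bromide by SN2 and the large excess of 7 keeps the second displacement to the 1,2-diaryloxyethane low.

Step 4
Reactants: 8 1-bromo-2-(2-bromoethoxy)benzene
Product: 9 1-bromo-2-(ethenyloxy)benzene (2-bromophenyl vinyl ether)
Conditions: KOtBu, THF, 0 °C to rt
Reagents that add atoms: none
Why: E2 elimination of HBr by the hindered alkoxide, which removes the hydrogen acidified by the neighbouring oxygen in preference to substitution, gives the aryl vinyl ether, and the aryl bromide is untouched at this temperature.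

Step 5
Reactants: 9 1-bromo-2-(ethenyloxy)benzene
Product: 10 1-bromo-2-(1,2-dibromoethoxy)benzene (racemic)
Conditions: Br2 (1.0 equiv), CH2Cl2, −78 °C; solvent removed cold, used crude
Reagents that add atoms: bromine, BrBr
Why: Electrophilic addition of bromine to the electron-rich enol ether double bond is far faster at −78 °C than substitution on the bromine-deactivated ring; the carbon bearing O and Br becomes a stereocentre without control (racemate), which does not matter because it is removed in step 6.

Step 6
Reactants: 10 1-bromo-2-(1,2-dibromoethoxy)benzene, 11 2-isopropoxy-4,4,5,5-tetramethyl-1,3,2-dioxaborolane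
Product: 16 2-[(2-bromophenoxy)ethynyl]-4,4,5,5-tetramethyl-1,3,2-dioxaborolane, via bromovinyl ether 12 (not isolated), via ethynyl ether 13 (not isolated), via lithium acetylide 14 (not isolated), via borate complex 15 (not isolated)
Conditions: LiN(iPr)2 (3.1 equiv), THF, −78 to −40 °C (10 added to the base); 11 (1.2 equiv), −78 °C; HCl in Et2O (1.1 equiv), −78 °C to rt; solvent exchanged for pentane, filtration under argon
Reagents that add atoms: 2-isopropoxy-4,4,5,5-tetramethyl-1,3,2-dioxaborolane (compound 11), CC(C)OB1OC(C)(C)C(C)(C)O1
Why: Two successive base-induced eliminations of HBr give first bromovinyl ether 12 (either geometric isomer of which eliminates again) and then ethynyl ether 13, which the third equivalent of the hindered amide deprotonates at once to acetylide 14; this adds to the trigonal boron of 11 to give the four-coordinate borate 15, from which anhydrous HCl removes isopropoxide as propan-2-ol and LiCl (standard borylation of a lithium acetylide), so the sensitive terminal ynol ether is trapped as it forms, no water reaches the push–pull alkyne, and the lithium amide at −78 °C should neither exchange the aryl bromine, as an alkyllithium would, nor form a benzyne at a useful rate.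

Step 7
Reactants: 5 2,3,4-tribromothiophene 1,1-dioxide, 16 2-[(2-bromophenoxy)ethynyl]-4,4,5,5-tetramethyl-1,3,2-dioxaborolane
Product: 18 2-[3,4,5-tribromo-2-(2-bromophenoxy)phenyl]-4,4,5,5-tetramethyl-1,3,2-dioxaborolane, via bridged sulfone adduct 17 (not isolated)
Conditions: 16 (1.5 equiv), toluene, 80 °C, slow addition of freshly made 5 in toluene, argon; SO2 vented
Reagents that add atoms: none
Why: Proposed new method: the tribrominated thiophene 1,1-dioxide is an electron-poor, non-aromatic diene and the aryloxy alkyne an electron-rich dienophile, so a (4+2) cycloaddition with inverse electron demand should occur on mild heating, and the 7-thiabicyclo[2.2.1]heptadiene 7,7-dioxide 17 should lose SO2 at once by cheletropic extrusion to give the benzene ring without any further redox step. The closest known reactions are the cycloadditions of tetrahalothiophene 1,1-dioxides with alkynes, which give tetrahalobenzenes after loss of SO2, and the cycloaddition–extrusion of alkynyl pinacol boronates with 2-pyrones, which gives aryl boronates; the pairing of a thiophene dioxide with an alkynyl boronate that is also an ynol ether has not been described. Ring A is closed by a concerted but asynchronous suprafacial addition of the two alkyne carbons to C2 and C5 of the diene (both new C–C bonds in one six-membered transition state), after which the sulfur bridge departs. No stereocentre remains, since the two bridgehead centres of 17 are racemic and vanish on aromatization. The step needs regioselectivity (boron-bearing carbon to the C5–H terminus, aryloxy-bearing carbon to the C2–Br terminus): the oxygen lone pair makes the boron-bearing carbon the nucleophilic end of the alkyne, attack at unsubstituted C5 places the developing negative charge on C2 where the sulfonyl group and bromine stabilize it, and the bulky boronate end also meets the C–H rather than the C–Br terminus. Self-dimerization of 5 through its free C5–H is held back by adding fresh 5 slowly to an excess of 16, and the aryl ynol ether has no β-hydrogen on its O-substituent for a retro-ene fragmentation, so it should tolerate the heating.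

Step 8
Reactants: 18 2-[3,4,5-tribromo-2-(2-bromophenoxy)phenyl]-4,4,5,5-tetramethyl-1,3,2-dioxaborolane
Product: 20 3,4,5-tribromo-2-(2-bromophenoxy)phenol (target), via aryl borate ester 19 (not isolated)
Conditions: H2O2 (30% aq.), NaOH (aq.), THF, 0 °C to rt; then dilute HCl
Reagents that add atoms: hydrogen peroxide, OO
Why: Hydroperoxide anion adds to boron, the aryl group shifts from boron to oxygen with loss of hydroxide to give borate ester 19, and hydrolysis frees the phenol (standard oxidation of an arylboronate), under conditions that leave aryl bromides and the diaryl ether untouched.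

**Compound list**

1 | tetrabromothiophene | Brc1sc(Br)c(Br)c1Br | starting material
2 | (3,4,5-tribromothiophen-2-yl)lithium | [Li]c1sc(Br)c(Br)c1Br | intermediate
3 | 2,3,4-tribromothiophene | Brc1scc(Br)c1Br | intermediate
4 | 2,3,4-tribromothiophene 1-oxide (racemic at sulfur) | O=S1C=C(Br)C(Br)=C1Br | intermediate
5 | 2,3,4-tribromothiophene 1,1-dioxide | O=S1(=O)C=C(Br)C(Br)=C1Br | intermediate
6 | 2-bromophenol | Oc1ccccc1Br | starting material
7 | 1,2-dibromoethane | BrCCBr | starting material
8 | 1-bromo-2-(2-bromoethoxy)benzene | BrCCOc1ccccc1Br | intermediate
9 | 1-bromo-2-(ethenyloxy)benzene | C=COc1ccccc1Br | intermediate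
10 | 1-bromo-2-(1,2-dibromoethoxy)benzene (racemic) | BrCC(Br)Oc1ccccc1Br | intermediate
11 | 2-isopropoxy-4,4,5,5-tetramethyl-1,3,2-dioxaborolane | CC(C)OB1OC(C)(C)C(C)(C)O1 | starting material
12 | 1-bromo-2-[(2-bromoethenyl)oxy]benzene (E/Z mixture) | BrC=COc1ccccc1Br | intermediate
13 | 1-bromo-2-(ethynyloxy)benzene (2-bromophenyl ethynyl ether) | C#COc1ccccc1Br | intermediate
14 | [(2-bromophenoxy)ethynyl]lithium | [Li]C#COc1ccccc1Br | intermediate
15 | lithium [(2-bromophenoxy)ethynyl](isopropoxy)(pinacolato)borate | [Li+].CC(C)O[B-]1(C#COc2ccccc2Br)OC(C)(C)C(C)(C)O1 | intermediate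
16 | 2-[(2-bromophenoxy)ethynyl]-4,4,5,5-tetramethyl-1,3,2-dioxaborolane | CC1(C)OB(C#COc2ccccc2Br)OC1(C)C | intermediate
17 | 1,5,6-tribromo-2-(2-bromophenoxy)-3-(4,4,5,5-tetramethyl-1,3,2-dioxaborolan-2-yl)-7-thiabicyclo[2.2.1]hepta-2,5-diene 7,7-dioxide (racemic; bridgeheads tied by the bicycle) | O=S1(=O)C2(Br)C(Br)=C(Br)C1C(B3OC(C)(C)C(C)(C)O3)=C2Oc4ccccc4Br | intermediate
18 | 2-[3,4,5-tribromo-2-(2-bromophenoxy)phenyl]-4,4,5,5-tetramethyl-1,3,2-dioxaborolane | CC1(C)OB(c2cc(Br)c(Br)c(Br)c2Oc2ccccc2Br)OC1(C)C | intermediate
19 | 2-[3,4,5-tribromo-2-(2-bromophenoxy)phenoxy]-4,4,5,5-tetramethyl-1,3,2-dioxaborolane | CC1(C)OB(Oc2cc(Br)c(Br)c(Br)c2Oc2ccccc2Br)OC1(C)C | intermediate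
20 | 3,4,5-tribromo-2-(2-bromophenoxy)phenol | Oc1cc(Br)c(Br)c(Br)c1Oc1ccccc1Br | target

**Step count**

Total: 8 steps. Longest linear sequence: 6 steps (steps 3 to 8, from 2-bromophenol 6); the diene branch (steps 1 and 2) joins at step 7.

**Steps most likely to fail**

1. Step 7 (proposed new method). The diene may dimerize through its free C5–H faster than it adds the alkyne, the alkyne may add in the reverse orientation, or the push–pull alkyne may decompose on heating. The fallback uses only established reactions, sets out from 2-bromophenol 6 and comes back to the route at target 20. Copper-promoted Ullmann condensation of 6 with purchased 2,3,4,5-tetrabromobenzoic acid (copper powder, CuI, K2CO3, DMF, 110 °C) should replace only the bromine next to the carboxylate, which binds the copper, and give 3,4,5-tribromo-2-(2-bromophenoxy)benzoic acid F1. Curtius rearrangement with diphenylphosphoryl azide and Et3N in toluene at 80 °C, through 3,4,5-tribromo-2-(2-bromophenoxy)benzoyl azide F2 and 1,2,3-tribromo-4-(2-bromophenoxy)-5-isocyanatobenzene F3, followed by aqueous acid hydrolysis, should give 3,4,5-tribromo-2-(2-bromophenoxy)aniline F4. Diazotization with NaNO2 in H2SO4/AcOH at 0 °C to 3,4,5-tribromo-2-(2-bromophenoxy)benzenediazonium hydrogen sulfate F5 and hydrolysis in hot dilute H2SO4 should give 20.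

2. Step 6. Hydrogen chloride may add across the electron-rich triple bond during the quench, the amine and its hydrochloride left from the eliminations may interfere with release of the boronate, or boron may be lost by hydrolysis of the push–pull alkyne on isolation. The fallback replaces boron by an oxidizable silicon group, sets out from dibromide 10 and comes back at target 20. Acetylide 14, generated from 10 with LiN(iPr)2 as in step 6, is trapped with 3-chloro-1,1,1,3,5,5,5-heptamethyltrisiloxane, which needs no acid quench, to give 3-[(2-bromophenoxy)ethynyl]-1,1,1,3,5,5,5-heptamethyltrisiloxane F6. Cycloaddition with 5 under the conditions of step 7, with the same orientation for the same electronic and steric reasons, should pass through 1,5,6-tribromo-2-(2-bromophenoxy)-3-(1,1,1,3,5,5,5-heptamethyltrisiloxan-3-yl)-7-thiabicyclo[2.2.1]hepta-2,5-diene 7,7-dioxide F7 to 3-[3,4,5-tribromo-2-(2-bromophenoxy)phenyl]-1,1,1,3,5,5,5-heptamethyltrisiloxane F8. Tamao oxidation (H2O2, KHCO3, tetrabutylammonium fluoride, THF/MeOH) of the aryl–silicon bond should then give 20.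

3. Step 2. Oxygen transfer to the electron-poor sulfur may stay incomplete, or the sulfone may self-condense through its unsubstituted α-position during work-up and storage. The fallback blocks that position with silicon, sets out from tetrabromothiophene 1 and comes back at sulfone 5. Thienyllithium 2, made as in step 1, is quenched with chlorotrimethylsilane instead of water to give 2,3,4-tribromo-5-(trimethylsilyl)thiophene F9. Oxidation with the same peracid, helped by the electron-releasing silyl group, should give 2,3,4-tribromo-5-(trimethylsilyl)thiophene 1,1-dioxide F10, which has no free α-hydrogen and should be storable. Fluoride-induced cleavage of the C–Si bond next to the sulfonyl group (tetrabutylammonium fluoride buffered with AcOH, wet THF, −20 °C) should release 5 just before step 7.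

**Further compounds**

F1 | step 7 | 3,4,5-tribromo-2-(2-bromophenoxy)benzoic acid | OC(=O)c1cc(Br)c(Br)c(Br)c1Oc1ccccc1Br
F2 | step 7 | 3,4,5-tribromo-2-(2-bromophenoxy)benzoyl azide | [N-]=[N+]=NC(=O)c1cc(Br)c(Br)c(Br)c1Oc1ccccc1Br
F3 | step 7 | 1,2,3-tribromo-4-(2-bromophenoxy)-5-isocyanatobenzene | O=C=Nc1cc(Br)c(Br)c(Br)c1Oc1ccccc1Br
F4 | step 7 | 3,4,5-tribromo-2-(2-bromophenoxy)aniline | Nc1cc(Br)c(Br)c(Br)c1Oc1ccccc1Br
F5 | step 7 | 3,4,5-tribromo-2-(2-bromophenoxy)benzenediazonium hydrogen sulfate | N#[N+]c1cc(Br)c(Br)c(Br)c1Oc1ccccc1Br.OS(=O)(=O)[O-]
F6 | step 6 | 3-[(2-bromophenoxy)ethynyl]-1,1,1,3,5,5,5-heptamethyltrisiloxane | C[Si](C#COc1ccccc1Br)(O[Si](C)(C)C)O[Si](C)(C)C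
F7 | step 6 | 1,5,6-tribromo-2-(2-bromophenoxy)-3-(1,1,1,3,5,5,5-heptamethyltrisiloxan-3-yl)-7-thiabicyclo[2.2.1]hepta-2,5-diene 7,7-dioxide (racemic) | O=S1(=O)C2(Br)C(Br)=C(Br)C1C([Si](C)(O[Si](C)(C)C)O[Si](C)(C)C)=C2Oc3ccccc3Br
F8 | step 6 | 3-[3,4,5-tribromo-2-(2-bromophenoxy)phenyl]-1,1,1,3,5,5,5-heptamethyltrisiloxane | C[Si](c1cc(Br)c(Br)c(Br)c1Oc1ccccc1Br)(O[Si](C)(C)C)O[Si](C)(C)C
F9 | step 2 | 2,3,4-tribromo-5-(trimethylsilyl)thiophene | C[Si](C)(C)c1sc(Br)c(Br)c1Br
F10 | step 2 | 2,3,4-tribromo-5-(trimethylsilyl)thiophene 1,1-dioxide | C[Si](C)(C)C1=C(Br)C(Br)=C(Br)S1(=O)=O
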